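A percent of the G charged is my unit, and I keep the ledger of that charge.

| flask | G | X | remark | time |
|---|---|---|---|---|
| summer | 0.079 M | 0.25 M | run made earlier |  |
| dawn | 1.5 M | 0.25 M | run made earlier |  |
| blue | 0.15 M | 0.250 M |  | 2.0 min |
| violet | 0.50 M | 0.250 M |  | 2.0 min |
| teal | 0.12 M | 0.250 M |  | 2.0 min |
| ochre | 0.80 M | 0.250 M |  | 2.0 min |
| amber | 2.0 M | 0.250 M |  | 2.0 min |

| run | time / s | L / % | G / % |
|---|---|---|---|
| summer | 10.0 | 54 | 18 |
| summer | 15.0 | 45 | 16 |
| summer | 25.0 | 37 | 13 |
| summer | 40.0 | 34 | 11 |
| summer | 50.0 | 28 | 13 |
| summer | 60.0 | 27 | 8 |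
| dawn | 10.0 | 14 | 2 |
| dawn | 15.0 | 13 | 2 |
| dawn | 25.0 | 9 | 3 |
| dawn | 30.0 | 9 | 5 |
| dawn | 40.0 | 9 | 4 |
| dawn | 50.0 | 6 | 3 |
| dawn | 60.0 | 5 | 0 |

(scatter of a reading: 1.5 percentage points)

- ranking by amount of L, in percent of the G charged, from high to low, at 2.0 min (blue / violet / teal / ochre / amber)
- the amount of L, in percent of the G charged of the flask you put first, at 2.0 min
- the amount of L, in percent of the G charged of the flask you put last, at 2.0 min

1. At 10.0 s in the summer run, L and G together read 72.0 % of the charge. At 10.0 s in the dawn run, they read 16.0 %. These are readings, with their scatter.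

2. The entry that closes the books is unread: 28.0 % of the summer charge and 84.0 % of the dawn charge. It is larger at the larger charge, with X the same in both, so I take it as G lost in pairs, competing with capture into the kept pool.

3. Missing over kept, a selectivity factor, should then rise in proportion to the charge. The summer run puts the proportion at 0.203 M and the dawn run at 0.286 M. Their mean, 0.244 M, carries the scatter of those readings and is my crossing charge: the charge of G at which, with X at 0.250 M, missing equals kept at 10.0 s, so that the kept share is the crossing charge over the sum of crossing charge and charge.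

4. The crossing charge gives teal a kept share of 67.1 % and amber a kept share of 10.9 %; both are estimates. I assume the kept pool has the same later fate in both, so I commit to L in teal being 6.16 times L in amber, with L falling as the charge rises.

5. The forecast gives teal > blue > violet > ochre > amber, with 10 % (6.5 % to 14 %) for teal and 1.4 % (0.6 % to 3 %) for amber, a ratio of 7.14 where mine differs. In its words: “percent L should therefore fall steadily as G rises”.

6. The flasks give teal > blue > violet > ochre > amber, with 19.1 % in teal and 2.97 % in amber, a ratio of 6.43. Teal stands at twice the forecast and amber at twice it. Teal has what the forecast's number has not: J at 23.3 % at 2.00 min.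

    L ⇌ J (K = 1.10, k = 0.0231 s⁻¹)
    G ⇌ L (K = 2.70, k = 0.354 s⁻¹)
    G + X → Z (k = 0.0179 M⁻¹ s⁻¹)
    2 G → E (k = 0.783 M⁻¹ s⁻¹)

7. At the start of amber, G goes into E 8.8 times as fast as into L (forward rate of that step alone), and amber's charge is 8.18 crossing charges. At 2.00 min that rate ratio in amber is 0.089, with G at 1.01 % and E at 90.7 %, the G it holds counted.

8. The neighbour is amber's flask with 0.50 M of G. The crossing charge gives it a kept share of 32.8 %, which is 3.01 times amber's share, so amber's L scaled by that factor estimates 8.94 % there. The computed flask gives 8.46 %.

(The earlier runs and the new flask stem from a simulated flask with made-up constants; scatter was added.)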